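How much ring still stands in larch at the end, and does a cooler flask keep more?

1. the flask that comes out highest in amount of ring, in percent of the substrate charged, or "all alike" when all lie within 1.5 percentage points (larch / alder / cedar / all alike)
2. ring at the end, in percent of the substrate charged, larch
3. ring at the end, in percent of the substrate charged, alder
4. ring at the end, in percent of the substrate charged, cedar

all flasks: substrate 10 mM
- gamma: activator 7.5 mM; temperature 100 °C; run made earlier
- larch: activator 15.0 mM; temperature 100 °C; time 25 min
- alder: activator 15.0 mM; temperature 40 °C; time 25 min
- cedar: activator 15.0 mM; temperature 70 °C; time 25 min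

- in percentages every species weighs as the substrate in it: one open dimer counts as two
- the numbers in the tables scatter with a standard deviation of 1.5 percentage points
- what may be going on: substrate + activator -> activated form; activated form -> ring; substrate + activated form -> open dimer; substrate <-> dormant form; activator + ring -> over-reaction product; ring <-> isomer of the product
- the earlier runs do not show what temperature does; that part of a forecast is a guess

You have one earlier flask, gamma, at the temperature of larch but with half the activator:

gamma run (percent of the substrate charged)

| time / min | ring / % | substrate / % |
|---|---|---|
| 0.667 | 10 | 51 |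
| 1.00 | 16 | 48 |
| 2.00 | 23 | 42 |
| 4.00 | 29 | 33 |
| 8.00 | 24 | 24 |

(standard deviation of a reading: 1.5 percentage points)

Ring in gamma has its highest reading, 29%, at 4.00 min, and reads 24% at 8.00 min. If larch peaks about as gamma did, which its larger charge of activator leaves open, a crude bracket for larch runs from zero to about that highest reading, and you can tighten both ends.

Treat the fall as a steady fractional loss. The two readings give 0.0473 min⁻¹. Read that as a floor for the loss if new ring was still arriving, as the fall in the substrate readings from 33% to 24% suggests.

Now divide ring gained by substrate lost up to 4.00 min, so that time drops out. This gives 0.433 ring per substrate lost, so if that share held, about 3.9 percentage points of ring arrived during that interval. Take that away from the later reading and you have the loss constant, the fraction of ring lost per minute with the arrivals removed (a pseudo-first-order constant): 0.0916 min⁻¹. This end is an estimate and no firm bound: the share counts ring still standing, and it takes all substrate lost as if it had gone the same way.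

Start larch from the same highest reading and run it to 25 min at gamma's pace, which is an assumption. On that assumption your estimate for ring lies between 4.24% and 10.7%. Gamma shows no temperature other than 100 °C, so for alder and cedar you can only guess.

The forecast gives larch 7%, which is inside the bracket, alder 11% and cedar 29%, and it puts cedar highest, “near the peak”.

Larch ends at 8.77%, inside the bracket, alder at 5.31%, and cedar comes out highest at 31.1%.

    substrate + activator → activated form (k = 8.10 L mol⁻¹ min⁻¹, Ea = 67.0 kJ mol⁻¹)
    activated form → ring (k = 2.30 min⁻¹, Ea = 91.0 kJ mol⁻¹)
    substrate + activated form → open dimer (k = 100 L mol⁻¹ min⁻¹, Ea = 36.0 kJ mol⁻¹)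
    substrate ⇌ dormant form (K = 2.30, k = 1.80 min⁻¹, Ea = 104 kJ mol⁻¹, ΔH = −42.0 kJ mol⁻¹)
    activator + ring → over-reaction product (k = 1.60 L mol⁻¹ min⁻¹, Ea = 51.0 kJ mol⁻¹)
    ring ⇌ isomer of the product (K = 6.30, k = 0.00830 min⁻¹, Ea = 99.0 kJ mol⁻¹, ΔH = 18.0 kJ mol⁻¹)
    (constants at 70 °C)

At the end larch holds 62.6% as isomer of the product, more than as ring. Larch's own fall from 20.9% at 12.5 min gives 0.0695 min⁻¹, between the two constants. Run gamma on from its reading at 8.00 min to 25 min: the constants give 5.06% and 10.7%, and gamma stands at 9.13%.

The numbers in the tables were computed with constants of no real substance; scatter was added.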